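- Saturday's: starting material 0.46 M; reagent in the second phase 0.92 M; run made earlier
- flask: starting material 0.46 M; reagent in the second phase 0.460 M; time 20 h; volume of the second phase over the first 0.50

- Saturday's (time / min: target / %, starting material / %): 10.0: 0.5, 99.5; 15.0: 0, 99.6; 20.0: 0.5, 99.3; 30.0: 0.1, 99.4; 50.0: 1.2, 98.7; 80.0: 1.7, 98.4; 120: 2.4, 97.1

(readings scatter by 0.3 percentage points)

- in the second phase: reagent in the second phase; everything else is in the first
- charges count per volume of the first phase; a concentration in a rate is the amount of a species over the volume of its own phase; every rate counts per litre of the first phase
- the earlier runs hold the two phases in the same ratio of volumes as the flask asked about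

- birch: doubling the transfer coefficient of the reagent in the second phase, all else as stated
- alder: doubling the amount of reagent in the second phase, all else as stated

- the target standing at 20 h, as a percentage of the starting material charged
- the change that raises the amount of target at 20 h, in percent of the starting material charged most ("none" if none brings more than 2 percentage points) (birch / alder / none)
- amount of target at 20 h, in percent of the starting material charged, after birch

**Easy step.** I start from the last target reading of Saturday's run, 2.4% after 120 min, which stands above the scatter of 0.3 percentage points. I assume that the pace in percent per hour follows [reagent in the second phase] and not the charge of starting material, a pseudo-first-order loss of starting material. For the flask, with 0.460 M against Saturday's 0.92 M, this comes to 167 h, the making time: the charge of starting material over the opening pace of target.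

**Fastest rung.** Saturday's readings show no delay beyond their scatter, and target already reads 1.2% at 50.0 min. So I take the passage of reagent between the phases as over far sooner than the making time, and I expect birch to change nothing.

**Middle rung.** The asked 20 h is ten times Saturday's last reading but shorter than the making time, so I hold the pace near its opening value. By this reckoning the flask makes 12.0% of the charge. On the same reckoning, alder halves the making time and gives 24.0% made, while birch stays at 12.0%.

**Slowest rung.** I can read no loss of target from Saturday's run: its last gap between starting material lost and target is 0.5 points, with a scatter of 0.3 points on each reading. So I commit to 12.0% as target made, and what stands is that less an unread loss.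

**The result.** The forecast gives 12% standing, alder as the best change and 15% after birch, a birch figure above my 12.0%, taken “as a hedge, with a wide range”. The flask gives 7.54%; alder is best and adds 5.5 points, while birch adds 0.013 points and gives 7.55%.

    reagent in the reaction phase ⇌ reagent in the second phase, rate k1*([reagent in the reaction phase] - [reagent in the second phase]/K1) per volume of the first phase (partition coefficient = 1.40, kL = 7.40 × 10⁻⁴ s⁻¹)
    starting material + reagent in the reaction phase → target (k = 8.30 × 10⁻⁶ M⁻¹ s⁻¹)
    reagent in the reaction phase + target → over-reacted product (k = 1.20 × 10⁻⁵ M⁻¹ s⁻¹)
    target ⇌ isomer of the product (K = 0.480, k = 1.90 × 10⁻⁶ s⁻¹)
    starting material + target → side product (k = 3.10 × 10⁻⁵ M⁻¹ s⁻¹)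

**Neighbouring flask.** Adding target, over-reacted product, isomer of the product and the side product with its double count taken out, the flask made 13.5% by 20 h, against 12.0% from the making time. The neighbouring flask charges 1.8 M of starting material with the same reagent and time, so the making time again gives 12.0%. Its sum is 10.9%. Target in the neighbouring flask stands at 2.36%, and side product, counted double, at 15.9%.

Readings and results are calculated for substances that don't exist, and the scatter is random.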